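**Strategy.** The carbocycle is opened at C7–C8 (C7 is the CHBr carbon, C8 its CH2 neighbour). The key step exploits the 1,4-relationship between C7 and the oxygen-bearing C9a across the six-membered ring. Both are first tied into a γ-lactone; iodine–lithium exchange at C8 then triggers attack on the lactone carbonyl C7. One operation closes the cyclohexane, turns the lactone carbonyl into the C7 ketone (later the bromide) and frees the C9a alkoxide that later closes the oxepene. The precursor is an iodoethyl γ-butyrolactone carrying a (Z)-enyne side chain, made by Evans alkylation and Felkin-controlled vinyl addition.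

Key step: step 10

Remark: locants follow the 1-benzoxepine skeleton of the target (O1, C2, C3, C4, C5, C5a, C6, C7, C8, C9, C9a) and are also used for the corresponding carbons of earlier intermediates; commercial (Z)-3-methylpent-2-en-4-yn-1-ol is taken as the pure Z isomer.

Step 1
Reactants: 1 (S)-4-benzyl-1,3-oxazolidin-2-one; 2 2,2-dimethylsuccinic anhydride
Product: 4 methyl 4-[(4S)-4-benzyl-2-oxo-1,3-oxazolidin-3-yl]-2,2-dimethyl-4-oxobutanoate, via lithium carboxylate 3 (not isolated)
Conditions: n-BuLi, THF, −78 °C; 2, −78 to 0 °C; then MeI, DMF, rt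
Reagents that add atoms: iodomethane, CI
Why: The lithiated oxazolidinone opens the anhydride at the unhindered carbonyl (next to CH2, not next to CMe2) in an N-acylation, and the lithium carboxylate is then O-methylated by SN2; no stereocenter is formed.

Step 2
Reactants: 5 (Z)-3-methylpent-2-en-4-yn-1-ol
Product: 7 (Z)-3-methyl-5-(trimethylsilyl)pent-2-en-4-yn-1-ol, via bis-silyl ether 6 (not isolated)
Conditions: EtMgBr (2.2 equiv), THF, 0 to 45 °C; Me3SiCl; then 1 M H2SO4, rt
Reagents that add atoms: chlorotrimethylsilane, C[Si](C)(C)Cl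
Why: C-Silylation of the terminal alkyne through the alkoxide/acetylide dianion, with only the labile O–Si bond cleaved on acidic work-up, masks the alkyne against 9-BBN and organometallics and leaves the Z alkene untouched.

Step 3
Reactants: 7 (Z)-3-methyl-5-(trimethylsilyl)pent-2-en-4-yn-1-ol
Product: 8 [(3Z)-5-bromo-3-methylpent-3-en-1-yn-1-yl]trimethylsilane
Conditions: CBr4, PPh3, CH2Cl2, 0 °C
Reagents that add atoms: tetrabromomethane, BrC(Br)(Br)Br
Why: Appel bromination of a primary allylic alcohol (SN2 on the alkoxyphosphonium ion) is mild enough to keep the Z geometry and the silyl alkyne.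

Step 4
Reactants: 4 methyl 4-[(4S)-4-benzyl-2-oxo-1,3-oxazolidin-3-yl]-2,2-dimethyl-4-oxobutanoate; 8 [(3Z)-5-bromo-3-methylpent-3-en-1-yn-1-yl]trimethylsilane
Product: 10 methyl (3S,5Z)-3-{[(4S)-4-benzyl-2-oxo-1,3-oxazolidin-3-yl]carbonyl}-2,2,6-trimethyl-8-(trimethylsilyl)oct-5-en-7-ynoate, via sodium enolate 9 (not isolated)
Conditions: NaN(SiMe3)2, THF, −78 °C; 8, −78 to −30 °C
Reagents that add atoms: none
Why: Evans asymmetric alkylation: the chelated sodium Z-enolate is alkylated by the reactive allylic bromide on the face opposite the benzyl group of the auxiliary, which sets the future C5a as S.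

Step 5
Reactants: 10 methyl (3S,5Z)-3-{[(4S)-4-benzyl-2-oxo-1,3-oxazolidin-3-yl]carbonyl}-2,2,6-trimethyl-8-(trimethylsilyl)oct-5-en-7-ynoate
Product: 12 (2S,4Z)-2-(1-methoxy-2-methyl-1-oxopropan-2-yl)-5-methyl-7-(trimethylsilyl)hept-4-en-6-ynoic acid, via peroxy acid 11 (not isolated)
Conditions: LiOH, H2O2, THF–H2O, 0 °C; then aq. Na2SO3; pH 3
Reagents that add atoms: hydrogen peroxide (as LiOOH), OO
Why: Hydroperoxide cleaves the exocyclic imide carbonyl selectively (Evans LiOOH hydrolysis) and sulfite reduces the peracid, while the neopentyl-type methyl ester is too hindered to be saponified at 0 °C and the auxiliary is recovered.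

Step 6
Reactants: 12 (2S,4Z)-2-(1-methoxy-2-methyl-1-oxopropan-2-yl)-5-methyl-7-(trimethylsilyl)hept-4-en-6-ynoic acid
Product: 14 methyl (3S,5Z)-3-acetyl-2,2,6-trimethyl-8-(trimethylsilyl)oct-5-en-7-ynoate, via acid chloride 13 (not isolated)
Conditions: (COCl)2, cat. DMF, CH2Cl2, 0 °C; evaporate; Me2CuLi, Et2O, −78 °C
Reagents that add atoms: lithium dimethylcuprate, [Li+].C[Cu-]C (methyl group); oxalyl chloride, O=C(Cl)C(Cl)=O (chlorine of intermediate 13 only)
Why: Acylation of a Gilman cuprate by an acid chloride stops at the methyl ketone, and the base-free conditions leave the hindered ester, the silyl alkyne and the α-stereocenter untouched.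

Step 7
Reactants: 14 methyl (3S,5Z)-3-acetyl-2,2,6-trimethyl-8-(trimethylsilyl)oct-5-en-7-ynoate
Product: 16 (4S,5S)-5-ethenyl-3,3,5-trimethyl-4-[(2Z)-3-methyl-5-(trimethylsilyl)pent-2-en-4-yn-1-yl]oxolan-2-one, via magnesium alkoxide 15 (not isolated)
Conditions: CH2=CHMgBr (1.3 equiv), LaCl3·2LiCl (0.3 equiv), THF, −78 °C to rt; aq. NH4Cl
Reagents that add atoms: vinylmagnesium bromide, C=C[Mg]Br
Why: Felkin–Anh 1,2-addition places the vinyl group anti to the very large tert-alkyl substituent of the α-stereocenter (CH2 inside, H outside), which sets the future C9a as S, and the tertiary alkoxide then closes the γ-lactone on the neighbouring methyl ester (5-exo-trig acyl substitution helped by the gem-dimethyl group).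

Step 8
Reactants: 16 (4S,5S)-5-ethenyl-3,3,5-trimethyl-4-[(2Z)-3-methyl-5-(trimethylsilyl)pent-2-en-4-yn-1-yl]oxolan-2-one
Product: 18 (4S,5S)-5-(2-hydroxyethyl)-3,3,5-trimethyl-4-[(2Z)-3-methyl-5-(trimethylsilyl)pent-2-en-4-yn-1-yl]oxolan-2-one, via alkylborane 17 (not isolated)
Conditions: 9-BBN, THF, 0 °C to rt; then H2O2, aq. NaOAc, 0 °C
Reagents that add atoms: hydrogen peroxide, OO (hydroxyl oxygen); 9-BBN, B1C2CCCC1CCC2 (boron of intermediate 17 only)
Why: Anti-Markovnikov hydroboration–oxidation in which 9-BBN selects the monosubstituted vinyl group over the trisubstituted enyne alkene and the silyl-capped alkyne, and buffered peroxide spares the lactone and the C–Si bond.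

Step 9
Reactants: 18 (4S,5S)-5-(2-hydroxyethyl)-3,3,5-trimethyl-4-[(2Z)-3-methyl-5-(trimethylsilyl)pent-2-en-4-yn-1-yl]oxolan-2-one
Product: 19 (4S,5S)-5-(2-iodoethyl)-3,3,5-trimethyl-4-[(2Z)-3-methyl-5-(trimethylsilyl)pent-2-en-4-yn-1-yl]oxolan-2-one
Conditions: I2, PPh3, imidazole, CH2Cl2, 0 °C to rt
Reagents that add atoms: iodine, II
Why: Garegg–Samuelsson iodination of the primary alcohol (SN2 on the alkoxyphosphonium ion) gives the exchange-ready primary iodide.

Step 10
Reactants: 19 (4S,5S)-5-(2-iodoethyl)-3,3,5-trimethyl-4-[(2Z)-3-methyl-5-(trimethylsilyl)pent-2-en-4-yn-1-yl]oxolan-2-one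
Product: 22 (3S,4S)-4-hydroxy-2,2,4-trimethyl-3-[(2Z)-3-methyl-5-(trimethylsilyl)pent-2-en-4-yn-1-yl]cyclohexan-1-one, via alkyllithium 20 (not isolated), via lithium hemiketalate 21 (not isolated)
Conditions: t-BuLi (2.05 equiv), Et2O–pentane, −78 °C, then to 0 °C; aq. NH4Cl
Reagents that add atoms: none
Why: Iodine–lithium exchange (faster at −78 °C than addition of t-BuLi to the hindered lactone; the second equivalent destroys t-BuI) gives primary alkyllithium 20, whose C8 adds to the lactone carbonyl C7 in an intramolecular nucleophilic acyl substitution. The closest known reaction type is the Parham-type cyclisation (halogen–metal exchange followed by attack on an ester) and its SmI2 variant on halo-lactones. The carbocycle closes in a 6-exo-trig mode through a boat-like transition state, giving the 7-oxabicyclo[2.2.1]heptane hemiketalate 21, which stores the carbonyl as an alkoxide so that no second addition occurs and opens to the 4-hydroxy ketone on protonation. No permanent stereocenter is created: C5a and C9a come from steps 4 and 7, and the transient hemiketal carbon is dictated by the bridge. The selectivity needed is chemoselectivity (exchange before carbonyl attack by t-BuLi, acyl attack before carbolithiation of the enyne or proton transfer), secured by the primary iodide, the silyl cap on the alkyne, the absence of acidic hydrogens and the proximity enforced by the quaternary C9a.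

Step 11
Reactants: 22 (3S,4S)-4-hydroxy-2,2,4-trimethyl-3-[(2Z)-3-methyl-5-(trimethylsilyl)pent-2-en-4-yn-1-yl]cyclohexan-1-one
Product: 23 (3S,4S)-4-hydroxy-2,2,4-trimethyl-3-[(2Z)-3-methylpent-2-en-4-yn-1-yl]cyclohexan-1-one
Conditions: K2CO3, MeOH, rt
Reagents that add atoms: none
Why: Base-mediated methanolysis of the alkynyl C–Si bond (protodesilylation) frees the terminal alkyne, and the γ-hydroxy ketone has no retro-aldol pathway.

Step 12
Reactants: 23 (3S,4S)-4-hydroxy-2,2,4-trimethyl-3-[(2Z)-3-methylpent-2-en-4-yn-1-yl]cyclohexan-1-one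
Product: 24 (5aS,9aS)-3,6,6,9a-tetramethyl-2-methylidene-2,5,5a,6,9,9a-hexahydro-1-benzoxepin-7(8H)-one
Conditions: Ph3PAuCl (5 mol %), AgOTf (5 mol %), CH2Cl2, 4 Å MS, rt
Reagents that add atoms: none
Why: Gold-catalysed alkynol cycloisomerisation: the cationic monovalent gold complex activates the terminal alkyne and the tertiary hydroxyl adds to its internal carbon (Markovnikov, 7-exo-dig), the Z alkene and the trans-diequatorial arrangement on the ring holding the two ends together, so that the trans ring fusion follows from C5a and C9a.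

Step 13
Reactants: 24 (5aS,9aS)-3,6,6,9a-tetramethyl-2-methylidene-2,5,5a,6,9,9a-hexahydro-1-benzoxepin-7(8H)-one
Product: 26 (2R,5aS,9aS)-2-(hydroxymethyl)-3,6,6,9a-tetramethyl-2,5,5a,6,9,9a-hexahydro-1-benzoxepin-7(8H)-one, via alkylborane 25 (not isolated)
Conditions: 9-BBN, THF, 0 °C to rt; then NaOH, H2O2, 0 °C
Reagents that add atoms: hydrogen peroxide, OO (hydroxyl oxygen); 9-BBN, B1C2CCCC1CCC2 (boron of intermediate 25 only)
Why: Hydroboration–oxidation of the exocyclic enol ether puts boron on the terminal carbon and delivers hydrogen to C2 from the face opposite the axial C9a methyl group (1,3-related to C2), which sets C2 as R, while 9-BBN leaves the hindered ketone and the trisubstituted ring alkene alone.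

Step 14
Reactants: 26 (2R,5aS,9aS)-2-(hydroxymethyl)-3,6,6,9a-tetramethyl-2,5,5a,6,9,9a-hexahydro-1-benzoxepin-7(8H)-one
Product: 27 (2R,5aS,7R,9aS)-2-(hydroxymethyl)-3,6,6,9a-tetramethyl-2,5,5a,6,7,8,9,9a-octahydro-1-benzoxepin-7-ol
Conditions: LiBH(s-Bu)3 (2.5 equiv), THF, −78 °C; aq. NH4Cl
Reagents that add atoms: none
Why: The bulky hydride attacks the C7 ketone of the conformationally locked trans-fused system from the equatorial direction (as in 4,4-dimethyl-3-keto steroids), which should give the axial 7R alcohol needed for inversion.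

Step 15
Reactants: 27 (2R,5aS,7R,9aS)-2-(hydroxymethyl)-3,6,6,9a-tetramethyl-2,5,5a,6,7,8,9,9a-octahydro-1-benzoxepin-7-ol
Product: 28 palisadin B, (2R,5aS,7S,9aS)-7-bromo-2-(bromomethyl)-3,6,6,9a-tetramethyl-2,5,5a,6,7,8,9,9a-octahydro-1-benzoxepine
Conditions: CBr4, PPh3, pyridine, CH2Cl2, 0 to 40 °C
Reagents that add atoms: tetrabromomethane, BrC(Br)(Br)Br
Why: Double Appel reaction in which the primary alcohol is brominated by SN2 and the axial alkoxyphosphonium ion at C7 is displaced by bromide with inversion to the equatorial 7S bromide, an inversion known for 3-hydroxy-2,2-dimethylcyclohexane units.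

**Compound list**

1 | (S)-4-benzyl-1,3-oxazolidin-2-one | O=C1N[C@@H](Cc2ccccc2)CO1 | starting material
2 | 2,2-dimethylsuccinic anhydride (3,3-dimethyloxolane-2,5-dione) | CC1(C)CC(=O)OC1=O | starting material
3 | lithium 4-[(4S)-4-benzyl-2-oxo-1,3-oxazolidin-3-yl]-2,2-dimethyl-4-oxobutanoate | [Li+].[O-]C(=O)C(C)(C)CC(=O)N1[C@@H](Cc2ccccc2)COC1=O | intermediate (not isolated)
4 | methyl 4-[(4S)-4-benzyl-2-oxo-1,3-oxazolidin-3-yl]-2,2-dimethyl-4-oxobutanoate | COC(=O)C(C)(C)CC(=O)N1[C@@H](Cc2ccccc2)COC1=O | intermediate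
5 | (Z)-3-methylpent-2-en-4-yn-1-ol | OC/C=C(C)\C#C | starting material
6 | trimethyl{[(2Z)-3-methyl-5-(trimethylsilyl)pent-2-en-4-yn-1-yl]oxy}silane | C[Si](C)(C)OC/C=C(C)\C#C[Si](C)(C)C | intermediate (not isolated)
7 | (Z)-3-methyl-5-(trimethylsilyl)pent-2-en-4-yn-1-ol | OC/C=C(C)\C#C[Si](C)(C)C | intermediate
8 | [(3Z)-5-bromo-3-methylpent-3-en-1-yn-1-yl]trimethylsilane | BrC/C=C(C)\C#C[Si](C)(C)C | intermediate
9 | sodium (Z)-enolate of 4 (O and CMe2 cis) | [Na+].COC(=O)C(C)(C)/C=C(\[O-])N1[C@@H](Cc2ccccc2)COC1=O | intermediate (not isolated)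
10 | methyl (3S,5Z)-3-{[(4S)-4-benzyl-2-oxo-1,3-oxazolidin-3-yl]carbonyl}-2,2,6-trimethyl-8-(trimethylsilyl)oct-5-en-7-ynoate | COC(=O)C(C)(C)[C@H](C/C=C(C)\C#C[Si](C)(C)C)C(=O)N1[C@@H](Cc2ccccc2)COC1=O | intermediate
11 | (2S,4Z)-2-(1-methoxy-2-methyl-1-oxopropan-2-yl)-5-methyl-7-(trimethylsilyl)hept-4-en-6-yneperoxoic acid | COC(=O)C(C)(C)[C@H](C/C=C(C)\C#C[Si](C)(C)C)C(=O)OO | intermediate (not isolated)
12 | (2S,4Z)-2-(1-methoxy-2-methyl-1-oxopropan-2-yl)-5-methyl-7-(trimethylsilyl)hept-4-en-6-ynoic acid | COC(=O)C(C)(C)[C@H](C/C=C(C)\C#C[Si](C)(C)C)C(O)=O | intermediate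
13 | acid chloride of 12 | COC(=O)C(C)(C)[C@H](C/C=C(C)\C#C[Si](C)(C)C)C(Cl)=O | intermediate (not isolated)
14 | methyl (3S,5Z)-3-acetyl-2,2,6-trimethyl-8-(trimethylsilyl)oct-5-en-7-ynoate | COC(=O)C(C)(C)[C@H](C/C=C(C)\C#C[Si](C)(C)C)C(C)=O | intermediate
15 | bromomagnesium alkoxide from vinyl addition to 14 (tertiary carbinol carbon S) | COC(=O)C(C)(C)[C@H](C/C=C(C)\C#C[Si](C)(C)C)[C@@](C)(O[Mg]Br)C=C | intermediate (not isolated)
16 | (4S,5S)-5-ethenyl-3,3,5-trimethyl-4-[(2Z)-3-methyl-5-(trimethylsilyl)pent-2-en-4-yn-1-yl]oxolan-2-one | O=C1O[C@@](C)(C=C)[C@@H](C/C=C(C)\C#C[Si](C)(C)C)C1(C)C | intermediate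
17 | B-alkyl-9-borabicyclo[3.3.1]nonane from 16 | O=C1O[C@@](C)(CCB2C3CCCC2CCC3)[C@@H](C/C=C(C)\C#C[Si](C)(C)C)C1(C)C | intermediate (not isolated)
18 | (4S,5S)-5-(2-hydroxyethyl)-3,3,5-trimethyl-4-[(2Z)-3-methyl-5-(trimethylsilyl)pent-2-en-4-yn-1-yl]oxolan-2-one | O=C1O[C@@](C)(CCO)[C@@H](C/C=C(C)\C#C[Si](C)(C)C)C1(C)C | intermediate
19 | (4S,5S)-5-(2-iodoethyl)-3,3,5-trimethyl-4-[(2Z)-3-methyl-5-(trimethylsilyl)pent-2-en-4-yn-1-yl]oxolan-2-one | O=C1O[C@@](C)(CCI)[C@@H](C/C=C(C)\C#C[Si](C)(C)C)C1(C)C | intermediate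
20 | primary alkyllithium from 19 | O=C1O[C@@](C)(CC[Li])[C@@H](C/C=C(C)\C#C[Si](C)(C)C)C1(C)C | intermediate (not isolated)
21 | lithium 7-oxabicyclo[2.2.1]heptan-1-olate (bridged hemiketalate; O bridges C7 and C9a) | [Li+].[O-][C@]12CC[C@](C)(O1)[C@@H](C/C=C(C)\C#C[Si](C)(C)C)C2(C)C | intermediate (not isolated)
22 | (3S,4S)-4-hydroxy-2,2,4-trimethyl-3-[(2Z)-3-methyl-5-(trimethylsilyl)pent-2-en-4-yn-1-yl]cyclohexan-1-one | O=C1CC[C@](C)(O)[C@@H](C/C=C(C)\C#C[Si](C)(C)C)C1(C)C | intermediate
23 | (3S,4S)-4-hydroxy-2,2,4-trimethyl-3-[(2Z)-3-methylpent-2-en-4-yn-1-yl]cyclohexan-1-one | O=C1CC[C@](C)(O)[C@@H](C/C=C(C)\C#C)C1(C)C | intermediate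
24 | (5aS,9aS)-3,6,6,9a-tetramethyl-2-methylidene-2,5,5a,6,9,9a-hexahydro-1-benzoxepin-7(8H)-one (trans-fused) | CC1=CC[C@H]2C(C)(C)C(=O)CC[C@]2(C)OC1=C | intermediate
25 | B-alkyl-9-borabicyclo[3.3.1]nonane from 24 (boron on the CH2 at C2) | CC1=CC[C@H]2C(C)(C)C(=O)CC[C@]2(C)O[C@H]1CB1C2CCCC1CCC2 | intermediate (not isolated)
26 | (2R,5aS,9aS)-2-(hydroxymethyl)-3,6,6,9a-tetramethyl-2,5,5a,6,9,9a-hexahydro-1-benzoxepin-7(8H)-one | CC1=CC[C@H]2C(C)(C)C(=O)CC[C@]2(C)O[C@H]1CO | intermediate
27 | (2R,5aS,7R,9aS)-2-(hydroxymethyl)-3,6,6,9a-tetramethyl-2,5,5a,6,7,8,9,9a-octahydro-1-benzoxepin-7-ol (axial 7-OH) | CC1=CC[C@H]2C(C)(C)[C@H](O)CC[C@]2(C)O[C@H]1CO | intermediate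
28 | palisadin B, (2R,5aS,7S,9aS)-7-bromo-2-(bromomethyl)-3,6,6,9a-tetramethyl-2,5,5a,6,7,8,9,9a-octahydro-1-benzoxepine | CC1=CC[C@H]2C(C)(C)[C@@H](Br)CC[C@]2(C)O[C@H]1CBr | target

**Step count.** Total: 15 steps. Longest linear sequence: 14 steps (5 to 28 through steps 2–4 and 5–15); 13 steps from 1 and 2.

**Steps most likely to fail**

Step 15. At the axial, neopentyl alkoxyphosphonium centre C7, E2 loss of the axial C8 hydrogen or a 1,2-methyl shift from C6 may outrun the hindered backside attack of bromide. The fallback replaces SN2 by a radical hydrogen transfer and sets out from keto alcohol 26. Condensation with N2H4·H2O in EtOH should give the hydrazone F1. Oxidation with CuBr2 and LiOt-Bu in THF should convert it, with loss of dinitrogen, into the geminal dibromide F2. Appel bromination of the primary alcohol (CBr4, PPh3) should then give the tribromide F3. Bu3SnH (1 equiv, Et3B, air, −78 °C) removes one geminal bromine faster than it touches the primary bromide. The α-bromo radical at C7 should take hydrogen from the open axial face (syn only to the axial hydrogens at C5a and C9), leaving bromine equatorial, and the sequence comes back to the route at 28.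

Step 12. The hindered tertiary hydroxyl may add too slowly, so that alkyne hydration or acid-promoted isomerisation and hydrolysis of the exocyclic enol ether take over. The fallback activates the alkyne with a stoichiometric halonium ion instead and sets out from 23. N-Iodosuccinimide with NaHCO3 in MeCN at 0 °C should close the same ring by anti iodoalkoxylation to the (E)-iodo enol ether F4. Bu3SnH with AIBN in benzene at 80 °C then removes the vinylic iodine, and the sequence comes back at 24.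

Step 10. The unstabilised alkyllithium may be quenched, or undergo Wurtz-type coupling, before it passes the strained boat-like transition state to the bridged hemiketalate. The fallback uses a stabilised carbanion whose acylation is driven by formation of a β-keto sulfone anion, and sets out from iodide 19. PhSO2Na in DMF at 60 °C should give the phenyl sulfone F5. LiN(SiMe3)2 (2.2 equiv) in THF from −78 to 0 °C generates the α-sulfonyl carbanion, which opens the lactone in a Claisen-type acylation to the hydroxy β-keto sulfone F6. SmI2 in THF–MeOH at −78 °C cleaves the C–S bond reductively, and the sequence comes back at 22.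

**Further compounds**

F1 | step 15 | hydrazone of 26 at C7 | CC1=CC[C@H]2C(C)(C)C(=NN)CC[C@]2(C)O[C@H]1CO
F2 | step 15 | (2R,5aS,9aS)-7,7-dibromo-2-(hydroxymethyl)-3,6,6,9a-tetramethyl-2,5,5a,6,7,8,9,9a-octahydro-1-benzoxepine | CC1=CC[C@H]2C(C)(C)C(Br)(Br)CC[C@]2(C)O[C@H]1CO
F3 | step 15 | (2R,5aS,9aS)-7,7-dibromo-2-(bromomethyl)-3,6,6,9a-tetramethyl-2,5,5a,6,7,8,9,9a-octahydro-1-benzoxepine | CC1=CC[C@H]2C(C)(C)C(Br)(Br)CC[C@]2(C)O[C@H]1CBr
F4 | step 12 | (5aS,9aS)-2-[(E)-iodomethylidene]-3,6,6,9a-tetramethyl-2,5,5a,6,9,9a-hexahydro-1-benzoxepin-7(8H)-one | CC1=CC[C@H]2C(C)(C)C(=O)CC[C@]2(C)O/C1=C/I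
F5 | step 10 | (4S,5S)-5-[2-(phenylsulfonyl)ethyl]-3,3,5-trimethyl-4-[(2Z)-3-methyl-5-(trimethylsilyl)pent-2-en-4-yn-1-yl]oxolan-2-one | O=C1O[C@@](C)(CCS(=O)(=O)c2ccccc2)[C@@H](C/C=C(C)\C#C[Si](C)(C)C)C1(C)C
F6 | step 10 | (3S,4S)-4-hydroxy-2,2,4-trimethyl-3-[(2Z)-3-methyl-5-(trimethylsilyl)pent-2-en-4-yn-1-yl]-6-(phenylsulfonyl)cyclohexan-1-one (mixture at C6) | O=C1C(S(=O)(=O)c2ccccc2)C[C@](C)(O)[C@@H](C/C=C(C)\C#C[Si](C)(C)C)C1(C)C
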